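The side chain is cut at C4'–C5', C12'–C13' and C24'–C25' (sulfone alkylations) and, decisively, at C10'–C11'. The key step exploits the acyclic saturated C5'–C12' run, on which the methyl stereocentres C7' and C11' are 1,5-related and cannot relay to each other. C7' (like C27') is bought with (S)-citronellol, and C11' is set by the ligand in a nickel-catalysed enantioconvergent Negishi coupling. In one operation a C5'–C10' primary alkylzinc bromide, carrying the C5' phenylsulfonyl handle, joins racemic N-benzyl-2-bromo-N-phenylpropanamide, forming C10'–C11' and 11'R. No ring is formed, and the naphthoquinone ring system enters last as its dimethyl ether.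

Key step: step 7

Remark on the structure: with C1' the ring-bound CH2 and C32' the chain end, the target has three stereocentres, 7'S, 11'R and 27'S. C13'–C32' is a C25 unit whose last two isoprene units are saturated, so (2E,6E)-farnesol can furnish only C13'–C24'; C25'–C32' with C27' comes from a second (S)-citronellol-derived piece.

Remark on the precursor: the C5' substituent of the zinc reagent is the phenylsulfonyl group needed for the last chain coupling instead of a protected hydroxyl, so one citronellol-derived sulfone feeds both C5'–C10' and C25'–C32'.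

Assumption: the (S,S) antipode of i-Pr-pybox is taken to give the 2R amide, by analogy with the sense of induction of this catalyst for higher α-alkyl bromoamides. The sense should be confirmed on a small scale and the (R,R) ligand used if it proves opposite.

Step 1
Reactants: 1 (S)-citronellol
Product: 2 (S)-citronellyl bromide
Conditions: CBr4, PPh3, CH2Cl2, 0 °C
Reagents that add atoms: carbon tetrabromide, BrC(Br)(Br)Br
Why: Appel bromination of a primary alcohol proceeds by SN2 at C1 under neutral conditions and should leave the trisubstituted alkene and the methyl-bearing stereocentre (future C7' and C27') untouched.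

Step 2
Reactants: 2 (S)-citronellyl bromide
Product: 3 [(3S)-3,7-dimethyloct-6-en-1-yl]sulfonylbenzene
Conditions: PhSO2Na, n-Bu4NI (cat.), DMF, 60 °C
Reagents that add atoms: sodium benzenesulfinate, [Na+].[O-]S(=O)c1ccccc1
Why: S-alkylation of the sulfinate by an unhindered primary bromide (SN2) should give the sulfone that serves both as the C5' handle and as the source of the C25'–C32' unit.

Step 3
Reactants: 3 [(3S)-3,7-dimethyloct-6-en-1-yl]sulfonylbenzene
Product: 5 (4S)-4-methyl-6-(phenylsulfonyl)hexan-1-ol, via (4S)-4-methyl-6-(phenylsulfonyl)hexanal 4 (not isolated)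
Conditions: O3, CH2Cl2/MeOH, −78 °C; then NaBH4 (excess), −78 °C → rt
Reagents that add atoms: ozone, O=[O+][O-]
Why: Ozonolysis with reductive work-up cleaves the only alkene and reduces the resulting aldehyde in the same flask to the C10' alcohol, the electron-poor phenyl sulfone being inert to ozone.

Step 4
Reactants: 5 (4S)-4-methyl-6-(phenylsulfonyl)hexan-1-ol
Product: 6 [(3S)-6-bromo-3-methylhexyl]sulfonylbenzene
Conditions: CBr4, PPh3, CH2Cl2, 0 °C
Reagents that add atoms: carbon tetrabromide, BrC(Br)(Br)Br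
Why: Appel bromination converts the primary C10' alcohol into the bromide by SN2 without affecting the sulfone or the C7' centre.

Step 5
Reactants: 6 [(3S)-6-bromo-3-methylhexyl]sulfonylbenzene
Product: 7 bromo[(4S)-4-methyl-6-(phenylsulfonyl)hexyl]zinc (titrated DMI solution)
Conditions: Zn dust, I2 (5 mol %), DMI, 70 °C
Reagents that add atoms: zinc, [Zn]
Why: Direct insertion of iodine-activated zinc into an unactivated primary alkyl bromide in a polar amide solvent is a standard route to alkylzinc bromides, and the sulfone α-C–H is no more acidic than those of the nitriles and esters such reagents tolerate.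

Step 6
Reactants: 8 2-bromopropanoyl bromide; 9 N-benzylaniline
Product: 10 rac-N-benzyl-2-bromo-N-phenylpropanamide
Conditions: Et3N, CH2Cl2, 0 °C → rt
Reagents that add atoms: none
Why: N-acylation of the secondary aniline by the acid bromide (nucleophilic acyl substitution) should give the racemic α-bromo amide, whose configuration is irrelevant because the next step is stereoconvergent.

Step 7
Reactants: 7 bromo[(4S)-4-methyl-6-(phenylsulfonyl)hexyl]zinc; 10 rac-N-benzyl-2-bromo-N-phenylpropanamide
Product: 11 (2R,6S)-N-benzyl-2,6-dimethyl-N-phenyl-8-(phenylsulfonyl)octanamide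
Conditions: 7 (1.3 equiv), NiCl2(glyme) (10 mol %), (S,S)-i-Pr-pybox (13 mol %), DMI/THF, 0 °C
Reagents that add atoms: none
Why: The pybox-ligated nickel alkyl formed by transmetalation from 7 abstracts bromine from either enantiomer of 10 to give one planar α-amido radical, which is captured at nickel to a trivalent dialkyl species that reductively eliminates with formation of C10'–C11'. The closest known reaction type is the nickel/pybox enantioconvergent Negishi alkylation of racemic α-bromo amides with primary alkylzinc halides, here applied to a new pair of partners. No ring is closed. The new stereocentre C11' is controlled by the ligand antipode alone (catalyst control), C7' lying three bonds from the zinc-bearing carbon and being too remote to match or mismatch. The step needs face selectivity between methyl and the amide group at the radical carbon and chemoselectivity for the C–Zn bond; these are secured by the N-benzyl-N-phenyl amide that the catalyst recognises, by the unbranched primary zinc carbon, and by a sulfone whose α-C–H is no more acidic than those of tolerated nitriles and esters.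

Step 8
Reactants: 11 (2R,6S)-N-benzyl-2,6-dimethyl-N-phenyl-8-(phenylsulfonyl)octanamide
Product: 12 (2R,6S)-2,6-dimethyl-8-(phenylsulfonyl)octan-1-ol
Conditions: LiAlH4, THF, 0 °C → rt
Reagents that add atoms: none
Why: Hydride reduction of the N-aryl tertiary amide proceeds with C–N cleavage (the weakly basic N-benzylanilide leaves from the tetrahedral intermediate) to the primary C12' alcohol, without enolising C11' or reducing the sulfone.

Step 9
Reactants: 12 (2R,6S)-2,6-dimethyl-8-(phenylsulfonyl)octan-1-ol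
Product: 13 [(3S,7R)-8-iodo-3,7-dimethyloctyl]sulfonylbenzene
Conditions: I2, PPh3, imidazole, CH2Cl2, 0 °C → rt
Reagents that add atoms: iodine, II
Why: Appel-type iodination activates the β-branched primary C12' alcohol by SN2 at the CH2 carbon only, so C11' is not touched.

Step 10
Reactants: 3 [(3S)-3,7-dimethyloct-6-en-1-yl]sulfonylbenzene
Product: 14 [(3S)-3,7-dimethyloctyl]sulfonylbenzene
Conditions: H2 (1 atm), Pd/C, EtOAc, rt
Reagents that add atoms: none
Why: Heterogeneous hydrogenation saturates the isolated trisubstituted alkene to the isopropyl terminus (C31') without creating a stereocentre, the sulfone and the future C27' centre being inert.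

Step 11
Reactants: 15 (2E,6E)-farnesol
Product: 16 benzyl (2E,6E)-farnesyl ether
Conditions: NaH, BnBr, n-Bu4NI (cat.), THF, 0 °C → rt
Reagents that add atoms: benzyl bromide, BrCc1ccccc1
Why: Williamson etherification of the allylic alkoxide masks the C13' oxygen with a group that survives allylic oxidation, bromination and organolithium chemistry.

Step 12
Reactants: 16 benzyl (2E,6E)-farnesyl ether
Product: 17 (2E,6E,10E)-12-(benzyloxy)-2,6,10-trimethyldodeca-2,6,10-trien-1-ol
Conditions: SeO2 (cat.), t-BuOOH, salicylic acid (cat.), CH2Cl2, 0 °C → rt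
Reagents that add atoms: selenium dioxide, O=[Se]=O; tert-butyl hydroperoxide (terminal oxidant), CC(C)(C)OO
Why: SeO2 allylic oxidation (ene reaction then [2,3]-sigmatropic shift) should attack the most electron-rich, least hindered terminal alkene at its (E)-methyl group, giving the (E)-allylic alcohol at C24'.

Step 13
Reactants: 17 (2E,6E,10E)-12-(benzyloxy)-2,6,10-trimethyldodeca-2,6,10-trien-1-ol
Product: 18 {[(2E,6E,10E)-12-bromo-3,7,11-trimethyldodeca-2,6,10-trien-1-yl]oxymethyl}benzene
Conditions: CBr4, PPh3, CH2Cl2, −20 °C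
Reagents that add atoms: carbon tetrabromide, BrC(Br)(Br)Br
Why: Appel bromination of the primary allylic alcohol at low temperature proceeds by SN2 without allylic transposition, so the C22'=C23' (E) geometry is kept.

Step 14
Reactants: 14 [(3S)-3,7-dimethyloctyl]sulfonylbenzene; 18 {[(2E,6E,10E)-12-bromo-3,7,11-trimethyldodeca-2,6,10-trien-1-yl]oxymethyl}benzene
Product: 20 {[(2E,6E,10E,15S)-3,7,11,15,19-pentamethyl-13-(phenylsulfonyl)icosa-2,6,10-trien-1-yl]oxymethyl}benzene (C13 epimers), via alpha-lithiated sulfone 19 (not isolated)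
Conditions: n-BuLi, THF, −78 °C; then 18, −78 → −20 °C
Reagents that add atoms: none
Why: Alkylation of an α-sulfonyl carbanion with a primary allylic bromide is a clean SN2 process that forms C24'–C25' without SN2' or E/Z leakage; the new C25' sulfonyl centre is removed in the next step.

Step 15
Reactants: 20 {[(2E,6E,10E,15S)-3,7,11,15,19-pentamethyl-13-(phenylsulfonyl)icosa-2,6,10-trien-1-yl]oxymethyl}benzene
Product: 21 (2E,6E,10E,15S)-3,7,11,15,19-pentamethylicosa-2,6,10-trien-1-ol
Conditions: Li, EtNH2/THF, −78 °C; then MeOH, H2O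
Reagents that add atoms: none
Why: Dissolving-metal reduction cleaves the alkyl C25'–S bond and the benzyl C–O bond in one operation (electron transfer to the two arenes), a standard finish for benzyl-protected polyprenyl sulfones, while the isolated trisubstituted alkenes and C27' are not reduced.

Step 16
Reactants: 21 (2E,6E,10E,15S)-3,7,11,15,19-pentamethylicosa-2,6,10-trien-1-ol
Product: 22 (2E,6E,10E,15S)-1-bromo-3,7,11,15,19-pentamethylicosa-2,6,10-triene
Conditions: PBr3, Et2O, 0 °C
Reagents that add atoms: phosphorus tribromide, BrP(Br)Br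
Why: PBr3 converts primary prenyl-type alcohols into the allylic bromides by SN2 with retention of the (E)-alkene, as in the standard preparation of farnesyl bromide.

Step 17
Reactants: 22 (2E,6E,10E,15S)-1-bromo-3,7,11,15,19-pentamethylicosa-2,6,10-triene
Product: 23 [(2E,6E,10E,15S)-3,7,11,15,19-pentamethylicosa-2,6,10-trien-1-yl]sulfonylbenzene
Conditions: PhSO2Na, DMF, 0 °C → rt
Reagents that add atoms: sodium benzenesulfinate, [Na+].[O-]S(=O)c1ccccc1
Why: Sulfinate S-alkylation at the primary allylic carbon (SN2) should give the C13' allylic sulfone with the C14'=C15' (E) geometry intact.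

Step 18
Reactants: 23 [(2E,6E,10E,15S)-3,7,11,15,19-pentamethylicosa-2,6,10-trien-1-yl]sulfonylbenzene; 13 [(3S,7R)-8-iodo-3,7-dimethyloctyl]sulfonylbenzene
Product: 25 1,1'-{[(3S,7R,10E,14E,18E,23S)-3,7,11,15,19,23,27-heptamethyloctacosa-10,14,18-triene-1,9-diyl]disulfonyl}dibenzene (C9 epimers), via lithiated allylic sulfone 24 (not isolated)
Conditions: n-BuLi, THF/DMPU, −78 °C; then 13, −78 → 0 °C
Reagents that add atoms: none
Why: The allylic sulfone is far more acidic than the alkyl sulfone of 13, so its configurationally stable α-anion alkylates the primary iodide by SN2 to form C12'–C13' without proton exchange, C11' being β to the reacting carbon and not epimerisable.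

Step 19
Reactants: 25 1,1'-{[(3S,7R,10E,14E,18E,23S)-3,7,11,15,19,23,27-heptamethyloctacosa-10,14,18-triene-1,9-diyl]disulfonyl}dibenzene
Product: 26 [(3S,7R,10E,14E,18E,23S)-3,7,11,15,19,23,27-heptamethyloctacosa-10,14,18-trien-1-yl]sulfonylbenzene
Conditions: PdCl2(dppp) (5 mol %), LiEt3BH, THF, 0 °C
Reagents that add atoms: none
Why: Zerovalent palladium formed in situ ionises only the allylic C13'–S bond to a π-allyl complex, and hydride is delivered to the less substituted terminus C13' (palladium-catalysed reductive desulfonylation), keeping the C14'=C15' (E) alkene and leaving the non-allylic C5' sulfone untouched.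

Step 20
Reactants: 27 menadione
Product: 29 1,4-dimethoxy-2-methylnaphthalene, via menadiol 28 (not isolated)
Conditions: Na2S2O4, n-Bu4NBr, THF/H2O, rt; then KOH, Me2SO4
Reagents that add atoms: dimethyl sulfate, COS(=O)(=O)OC
Why: Dithionite reduction of the quinone and O-methylation of the hydroquinone dianion in the same flask is a standard reductive methylation that masks the quinone for the organometallic steps.

Step 21
Reactants: 29 1,4-dimethoxy-2-methylnaphthalene
Product: 30 2-bromo-1,4-dimethoxy-3-methylnaphthalene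
Conditions: Br2, CH2Cl2, 0 °C
Reagents that add atoms: bromine, BrBr
Why: Electrophilic aromatic bromination occurs at C3, the only free position of the doubly activated ring.

Step 22
Reactants: 30 2-bromo-1,4-dimethoxy-3-methylnaphthalene; 31 prenyl bromide
Product: 33 1,4-dimethoxy-2-methyl-3-(3-methylbut-2-en-1-yl)naphthalene, via aryl Grignard reagent 32 (not isolated)
Conditions: Mg, THF, reflux; then CuI (5 mol %), 31, 0 °C
Reagents that add atoms: none
Why: Copper-catalysed allylation of the aryl Grignard reagent at the primary carbon of prenyl bromide (SN2 mode) installs C1'–C4' with its two methyl groups.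

Step 23
Reactants: 33 1,4-dimethoxy-2-methyl-3-(3-methylbut-2-en-1-yl)naphthalene
Product: 34 (2E)-4-(1,4-dimethoxy-3-methylnaphthalen-2-yl)-2-methylbut-2-en-1-ol
Conditions: SeO2 (cat.), t-BuOOH, CH2Cl2, 0 °C → rt
Reagents that add atoms: selenium dioxide, O=[Se]=O; tert-butyl hydroperoxide (terminal oxidant), CC(C)(C)OO
Why: SeO2 allylic oxidation of a trisubstituted alkene takes place at the more substituted terminus on the (E)-methyl group, so C4' is hydroxylated with (E) geometry at C2'=C3' while the C1' methylene at the other terminus is not attacked.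

Step 24
Reactants: 34 (2E)-4-(1,4-dimethoxy-3-methylnaphthalen-2-yl)-2-methylbut-2-en-1-ol
Product: 35 2-[(2E)-4-bromo-3-methylbut-2-en-1-yl]-1,4-dimethoxy-3-methylnaphthalene
Conditions: CBr4, PPh3, CH2Cl2, −20 °C
Reagents that add atoms: carbon tetrabromide, BrC(Br)(Br)Br
Why: Appel bromination of the primary allylic alcohol gives the C4' bromide by SN2 with the (E)-alkene retained.

Step 25
Reactants: 26 [(3S,7R,10E,14E,18E,23S)-3,7,11,15,19,23,27-heptamethyloctacosa-10,14,18-trien-1-yl]sulfonylbenzene; 35 2-[(2E)-4-bromo-3-methylbut-2-en-1-yl]-1,4-dimethoxy-3-methylnaphthalene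
Product: 37 1,4-dimethoxy-2-methyl-3-[(2E,7S,11R,14E,18E,22E,27S)-3,7,11,15,19,23,27,31-octamethyl-5-(phenylsulfonyl)dotriaconta-2,14,18,22-tetraen-1-yl]naphthalene (C5' epimers), via alpha-lithiated sulfone 36 (not isolated)
Conditions: n-BuLi, THF, −78 °C; then 35, −78 → −20 °C
Reagents that add atoms: none
Why: The only acidic site of 26 is the C5' methylene next to sulfur, and its anion alkylates the primary allylic bromide by SN2 to form C4'–C5' with the C2'=C3' (E) geometry preserved.

Step 26
Reactants: 37 1,4-dimethoxy-2-methyl-3-[(2E,7S,11R,14E,18E,22E,27S)-3,7,11,15,19,23,27,31-octamethyl-5-(phenylsulfonyl)dotriaconta-2,14,18,22-tetraen-1-yl]naphthalene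
Product: 38 1,4-dimethoxy-2-methyl-3-[(2E,7S,11R,14E,18E,22E,27S)-3,7,11,15,19,23,27,31-octamethyldotriaconta-2,14,18,22-tetraen-1-yl]naphthalene
Conditions: Na(Hg) (6 %), Na2HPO4, THF/MeOH, −20 °C → rt
Reagents that add atoms: none
Why: Reductive desulfonylation by single-electron transfer from sodium amalgam cleaves the non-allylic C5'–S bond, so no alkene can migrate, and the dimethoxynaphthalene and isolated alkenes are harder to reduce than the phenyl sulfone.

Step 27
Reactants: 38 1,4-dimethoxy-2-methyl-3-[(2E,7S,11R,14E,18E,22E,27S)-3,7,11,15,19,23,27,31-octamethyldotriaconta-2,14,18,22-tetraen-1-yl]naphthalene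
Product: 39 2-methyl-3-[(2E,7S,11R,14E,18E,22E,27S)-3,7,11,15,19,23,27,31-octamethyldotriaconta-2,14,18,22-tetraen-1-yl]naphthalene-1,4-dione (target)
Conditions: (NH4)2Ce(NO3)6, MeCN/CH2Cl2/H2O, 0 °C
Reagents that add atoms: water, O
Why: Oxidative demethylation of the 1,4-dimethoxyarene by tetravalent cerium gives the para-quinone, its carbonyl oxygens coming from water, and is fast enough at 0 °C to spare the isolated trisubstituted alkenes and the three stereocentres.

Compound list

1 | (S)-citronellol | OCC[C@@H](C)CCC=C(C)C | starting material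
2 | (S)-citronellyl bromide, (6S)-8-bromo-2,6-dimethyloct-2-ene | BrCC[C@@H](C)CCC=C(C)C | intermediate
3 | [(3S)-3,7-dimethyloct-6-en-1-yl]sulfonylbenzene | O=S(=O)(CC[C@@H](C)CCC=C(C)C)c1ccccc1 | intermediate
4 | (4S)-4-methyl-6-(phenylsulfonyl)hexanal | O=S(=O)(CC[C@@H](C)CCC=O)c1ccccc1 | intermediate (not isolated)
5 | (4S)-4-methyl-6-(phenylsulfonyl)hexan-1-ol | O=S(=O)(CC[C@@H](C)CCCO)c1ccccc1 | intermediate
6 | [(3S)-6-bromo-3-methylhexyl]sulfonylbenzene | O=S(=O)(CC[C@@H](C)CCCBr)c1ccccc1 | intermediate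
7 | bromo[(4S)-4-methyl-6-(phenylsulfonyl)hexyl]zinc | O=S(=O)(CC[C@@H](C)CCC[Zn]Br)c1ccccc1 | intermediate (key-step precursor)
8 | 2-bromopropanoyl bromide | CC(Br)C(=O)Br | starting material
9 | N-benzylaniline | C(Nc1ccccc1)c1ccccc1 | starting material
10 | rac-N-benzyl-2-bromo-N-phenylpropanamide | CC(Br)C(=O)N(Cc1ccccc1)c1ccccc1 | intermediate (key-step precursor)
11 | (2R,6S)-N-benzyl-2,6-dimethyl-N-phenyl-8-(phenylsulfonyl)octanamide | O=S(=O)(CC[C@@H](C)CCC[C@@H](C)C(=O)N(Cc1ccccc1)c1ccccc1)c1ccccc1 | intermediate (key-step product)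
12 | (2R,6S)-2,6-dimethyl-8-(phenylsulfonyl)octan-1-ol | O=S(=O)(CC[C@@H](C)CCC[C@@H](C)CO)c1ccccc1 | intermediate
13 | [(3S,7R)-8-iodo-3,7-dimethyloctyl]sulfonylbenzene | O=S(=O)(CC[C@@H](C)CCC[C@@H](C)CI)c1ccccc1 | intermediate
14 | [(3S)-3,7-dimethyloctyl]sulfonylbenzene | O=S(=O)(CC[C@@H](C)CCCC(C)C)c1ccccc1 | intermediate
15 | (2E,6E)-farnesol | CC(C)=CCC/C(C)=C/CC/C(C)=C/CO | starting material
16 | benzyl (2E,6E)-farnesyl ether | CC(C)=CCC/C(C)=C/CC/C(C)=C/COCc1ccccc1 | intermediate
17 | (2E,6E,10E)-12-(benzyloxy)-2,6,10-trimethyldodeca-2,6,10-trien-1-ol | OC/C(C)=C/CC/C(C)=C/CC/C(C)=C/COCc1ccccc1 | intermediate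
18 | {[(2E,6E,10E)-12-bromo-3,7,11-trimethyldodeca-2,6,10-trien-1-yl]oxymethyl}benzene | BrC/C(C)=C/CC/C(C)=C/CC/C(C)=C/COCc1ccccc1 | intermediate
19 | [(3S)-3,7-dimethyl-1-(phenylsulfonyl)octyl]lithium | [Li]C(C[C@@H](C)CCCC(C)C)S(=O)(=O)c1ccccc1 | intermediate (not isolated)
20 | {[(2E,6E,10E,15S)-3,7,11,15,19-pentamethyl-13-(phenylsulfonyl)icosa-2,6,10-trien-1-yl]oxymethyl}benzene (C13 epimers) | O=S(=O)(C(C/C(C)=C/CC/C(C)=C/CC/C(C)=C/COCc1ccccc1)C[C@@H](C)CCCC(C)C)c1ccccc1 | intermediate
21 | (2E,6E,10E,15S)-3,7,11,15,19-pentamethylicosa-2,6,10-trien-1-ol | OC/C=C(\C)CC/C=C(\C)CC/C=C(\C)CCC[C@@H](C)CCCC(C)C | intermediate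
22 | (2E,6E,10E,15S)-1-bromo-3,7,11,15,19-pentamethylicosa-2,6,10-triene | BrC/C=C(\C)CC/C=C(\C)CC/C=C(\C)CCC[C@@H](C)CCCC(C)C | intermediate
23 | [(2E,6E,10E,15S)-3,7,11,15,19-pentamethylicosa-2,6,10-trien-1-yl]sulfonylbenzene | O=S(=O)(C/C=C(\C)CC/C=C(\C)CC/C=C(\C)CCC[C@@H](C)CCCC(C)C)c1ccccc1 | intermediate
24 | [(2E,6E,10E,15S)-3,7,11,15,19-pentamethyl-1-(phenylsulfonyl)icosa-2,6,10-trien-1-yl]lithium | [Li]C(/C=C(\C)CC/C=C(\C)CC/C=C(\C)CCC[C@@H](C)CCCC(C)C)S(=O)(=O)c1ccccc1 | intermediate (not isolated)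
25 | 1,1'-{[(3S,7R,10E,14E,18E,23S)-3,7,11,15,19,23,27-heptamethyloctacosa-10,14,18-triene-1,9-diyl]disulfonyl}dibenzene (C9 epimers) | O=S(=O)(CC[C@@H](C)CCC[C@@H](C)CC(/C=C(\C)CC/C=C(\C)CC/C=C(\C)CCC[C@@H](C)CCCC(C)C)S(=O)(=O)c1ccccc1)c1ccccc1 | intermediate
26 | [(3S,7R,10E,14E,18E,23S)-3,7,11,15,19,23,27-heptamethyloctacosa-10,14,18-trien-1-yl]sulfonylbenzene | O=S(=O)(CC[C@@H](C)CCC[C@@H](C)CC/C=C(\C)CC/C=C(\C)CC/C=C(\C)CCC[C@@H](C)CCCC(C)C)c1ccccc1 | intermediate
27 | menadione | CC1=CC(=O)c2ccccc2C1=O | starting material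
28 | menadiol, 2-methylnaphthalene-1,4-diol | Cc1cc(O)c2ccccc2c1O | intermediate (not isolated)
29 | 1,4-dimethoxy-2-methylnaphthalene | Cc1cc(OC)c2ccccc2c1OC | intermediate
30 | 2-bromo-1,4-dimethoxy-3-methylnaphthalene | Cc1c(Br)c(OC)c2ccccc2c1OC | intermediate
31 | prenyl bromide, 1-bromo-3-methylbut-2-ene | CC(C)=CCBr | starting material
32 | (1,4-dimethoxy-3-methylnaphthalen-2-yl)magnesium bromide | Cc1c([Mg]Br)c(OC)c2ccccc2c1OC | intermediate (not isolated)
33 | 1,4-dimethoxy-2-methyl-3-(3-methylbut-2-en-1-yl)naphthalene | Cc1c(CC=C(C)C)c(OC)c2ccccc2c1OC | intermediate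
34 | (2E)-4-(1,4-dimethoxy-3-methylnaphthalen-2-yl)-2-methylbut-2-en-1-ol | Cc1c(C/C=C(\C)CO)c(OC)c2ccccc2c1OC | intermediate
35 | 2-[(2E)-4-bromo-3-methylbut-2-en-1-yl]-1,4-dimethoxy-3-methylnaphthalene | Cc1c(C/C=C(\C)CBr)c(OC)c2ccccc2c1OC | intermediate
36 | [(3S,7R,10E,14E,18E,23S)-3,7,11,15,19,23,27-heptamethyl-1-(phenylsulfonyl)octacosa-10,14,18-trien-1-yl]lithium | [Li]C(C[C@@H](C)CCC[C@@H](C)CC/C=C(\C)CC/C=C(\C)CC/C=C(\C)CCC[C@@H](C)CCCC(C)C)S(=O)(=O)c1ccccc1 | intermediate (not isolated)
37 | 1,4-dimethoxy-2-methyl-3-[(2E,7S,11R,14E,18E,22E,27S)-3,7,11,15,19,23,27,31-octamethyl-5-(phenylsulfonyl)dotriaconta-2,14,18,22-tetraen-1-yl]naphthalene (C5' epimers) | Cc1c(C/C=C(\C)CC(C[C@@H](C)CCC[C@@H](C)CC/C=C(\C)CC/C=C(\C)CC/C=C(\C)CCC[C@@H](C)CCCC(C)C)S(=O)(=O)c3ccccc3)c(OC)c2ccccc2c1OC | intermediate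
38 | 1,4-dimethoxy-2-methyl-3-[(2E,7S,11R,14E,18E,22E,27S)-3,7,11,15,19,23,27,31-octamethyldotriaconta-2,14,18,22-tetraen-1-yl]naphthalene | Cc1c(C/C=C(\C)CCC[C@@H](C)CCC[C@@H](C)CC/C=C(\C)CC/C=C(\C)CC/C=C(\C)CCC[C@@H](C)CCCC(C)C)c(OC)c2ccccc2c1OC | intermediate
39 | 2-methyl-3-[(2E,7S,11R,14E,18E,22E,27S)-3,7,11,15,19,23,27,31-octamethyldotriaconta-2,14,18,22-tetraen-1-yl]naphthalene-1,4-dione | CC1=C(C/C=C(\C)CCC[C@@H](C)CCC[C@@H](C)CC/C=C(\C)CC/C=C(\C)CC/C=C(\C)CCC[C@@H](C)CCCC(C)C)C(=O)c2ccccc2C1=O | target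

Total step count: 27.
Longest linear sequence: 13 steps (steps 1–5, 7–9, 18, 19, 25–27, from (S)-citronellol).

Steps most likely to fail

1. Step 7 (key step). What may go wrong: incomplete catalyst control over which face of the small α-methyl amido radical is captured, which would erode the C11' ratio in a 1,5-diastereomer pair that cannot be separated; or slow transmetalation of the sulfonyl-bearing zinc reagent. The fallback sets out from 3 and returns at 12, and sets C11' by asymmetric hydrogenation instead of cross-coupling. Ozonolysis of 3 with Me2S work-up would isolate (4S)-4-methyl-6-(phenylsulfonyl)hexanal 4. Wittig olefination with Ph3P=C(CH3)CO2Et in CH2Cl2 should give ethyl (2E,6S)-2,6-dimethyl-8-(phenylsulfonyl)oct-2-enoate F1. Hydrolysis with LiOH in THF/H2O would give (2E,6S)-2,6-dimethyl-8-(phenylsulfonyl)oct-2-enoic acid F2. Hydrogenation of this tiglic-acid-type substrate with Ru(OAc)2(BINAP) (antipode chosen to give 2R), H2, MeOH should give (2R,6S)-2,6-dimethyl-8-(phenylsulfonyl)octanoic acid F3. LiAlH4 reduction then rejoins the route at 12.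

2. Step 12. What may go wrong: imperfect site selectivity of the allylic oxidation among three trisubstituted alkenes, and over-oxidation of the new alcohol to the enal. The fallback sets out from 16 and returns at 17, and builds the (E)-allylic alcohol by cleavage and olefination instead of C–H oxidation. NBS in THF/H2O at 0 °C should form the terminal bromohydrin (6E,10E)-12-(benzyloxy)-3-bromo-2,6,10-trimethyldodeca-6,10-dien-2-ol F4. K2CO3 in MeOH closes it to 2-[(3E,7E)-9-(benzyloxy)-3,7-dimethylnona-3,7-dien-1-yl]-3,3-dimethyloxirane F5. HIO4 in THF/Et2O cleaves the epoxide to (4E,8E)-10-(benzyloxy)-4,8-dimethyldeca-4,8-dienal F6. Wittig olefination with Ph3P=C(CH3)CO2Et gives ethyl (2E,6E,10E)-12-(benzyloxy)-2,6,10-trimethyldodeca-2,6,10-trienoate F7. Reduction with i-Bu2AlH in CH2Cl2 at −78 °C then gives 17.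

3. Step 15. What may go wrong: over-reduction, that is, loss of the allylic C13' oxygen by C–O cleavage alongside or instead of debenzylation. The fallback sets out from 15 and returns at 21, and uses a silyl ether so that C–S cleavage and O-deprotection are separate, orthogonal operations. TBSCl and imidazole should give tert-butyldimethyl{[(2E,6E)-3,7,11-trimethyldodeca-2,6,10-trien-1-yl]oxy}silane F8. SeO2/t-BuOOH as in step 12 gives (2E,6E,10E)-12-[(tert-butyldimethylsilyl)oxy]-2,6,10-trimethyldodeca-2,6,10-trien-1-ol F9. CBr4/PPh3 gives {[(2E,6E,10E)-12-bromo-3,7,11-trimethyldodeca-2,6,10-trien-1-yl]oxy}(tert-butyl)dimethylsilane F10. Alkylation of the lithiated sulfone 19 as in step 14 gives tert-butyldimethyl{[(2E,6E,10E,15S)-3,7,11,15,19-pentamethyl-13-(phenylsulfonyl)icosa-2,6,10-trien-1-yl]oxy}silane F11. Na(Hg), Na2HPO4 in THF/MeOH removes only the sulfonyl group to give tert-butyldimethyl{[(2E,6E,10E,15S)-3,7,11,15,19-pentamethylicosa-2,6,10-trien-1-yl]oxy}silane F12. n-Bu4NF in THF then gives 21.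

Further compounds

F1 | step 7 | ethyl (2E,6S)-2,6-dimethyl-8-(phenylsulfonyl)oct-2-enoate | O=S(=O)(CC[C@@H](C)CC/C=C(\C)C(=O)OCC)c1ccccc1
F2 | step 7 | (2E,6S)-2,6-dimethyl-8-(phenylsulfonyl)oct-2-enoic acid | O=S(=O)(CC[C@@H](C)CC/C=C(\C)C(=O)O)c1ccccc1
F3 | step 7 | (2R,6S)-2,6-dimethyl-8-(phenylsulfonyl)octanoic acid | O=S(=O)(CC[C@@H](C)CCC[C@@H](C)C(=O)O)c1ccccc1
F4 | step 12 | (6E,10E)-12-(benzyloxy)-3-bromo-2,6,10-trimethyldodeca-6,10-dien-2-ol (racemic at C3) | CC(C)(O)C(Br)CC/C(C)=C/CC/C(C)=C/COCc1ccccc1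
F5 | step 12 | 2-[(3E,7E)-9-(benzyloxy)-3,7-dimethylnona-3,7-dien-1-yl]-3,3-dimethyloxirane (racemic) | CC1(C)OC1CC/C(C)=C/CC/C(C)=C/COCc1ccccc1
F6 | step 12 | (4E,8E)-10-(benzyloxy)-4,8-dimethyldeca-4,8-dienal | O=CCC/C(C)=C/CC/C(C)=C/COCc1ccccc1
F7 | step 12 | ethyl (2E,6E,10E)-12-(benzyloxy)-2,6,10-trimethyldodeca-2,6,10-trienoate | CCOC(=O)/C(C)=C/CC/C(C)=C/CC/C(C)=C/COCc1ccccc1
F8 | step 15 | tert-butyldimethyl{[(2E,6E)-3,7,11-trimethyldodeca-2,6,10-trien-1-yl]oxy}silane | CC(C)=CCC/C(C)=C/CC/C(C)=C/CO[Si](C)(C)C(C)(C)C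
F9 | step 15 | (2E,6E,10E)-12-[(tert-butyldimethylsilyl)oxy]-2,6,10-trimethyldodeca-2,6,10-trien-1-ol | OC/C(C)=C/CC/C(C)=C/CC/C(C)=C/CO[Si](C)(C)C(C)(C)C
F10 | step 15 | {[(2E,6E,10E)-12-bromo-3,7,11-trimethyldodeca-2,6,10-trien-1-yl]oxy}(tert-butyl)dimethylsilane | BrC/C(C)=C/CC/C(C)=C/CC/C(C)=C/CO[Si](C)(C)C(C)(C)C
F11 | step 15 | tert-butyldimethyl{[(2E,6E,10E,15S)-3,7,11,15,19-pentamethyl-13-(phenylsulfonyl)icosa-2,6,10-trien-1-yl]oxy}silane (C13 epimers) | O=S(=O)(C(C/C(C)=C/CC/C(C)=C/CC/C(C)=C/CO[Si](C)(C)C(C)(C)C)C[C@@H](C)CCCC(C)C)c1ccccc1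
F12 | step 15 | tert-butyldimethyl{[(2E,6E,10E,15S)-3,7,11,15,19-pentamethylicosa-2,6,10-trien-1-yl]oxy}silane | CC(C)(C)[Si](C)(C)OC/C=C(\C)CC/C=C(\C)CC/C=C(\C)CCC[C@@H](C)CCCC(C)C
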